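The numbers in the tables are calculated for an exercise.

- E and J cannot be the whole of the charge: the cedar run ends at 20% E and 36% J, a sum of 56.0%.

| flask | J | D | remark | time | volume of the second phase over the first |
|---|---|---|---|---|---|
| cedar | 5 mM | 1.1 equiv | run made earlier |  |  |
| alder | 20 mM | 1.1 equiv | run made earlier |  |  |
| flask | 10 mM | 1.10 equiv |  | 15 min | 2.0 |

- cedar (time / min: E / %, J / %): 1.33: 7, 81; 2.50: 12, 75; 4.00: 16, 62; 5.00: 17, 54; 6.00: 18, 51; 8.00: 19, 41; 10.0: 20, 36
- alder (time / min: E / %, J / %): 0.500: 11, 83; 1.33: 22, 63; 2.50: 23, 43; 4.00: 27, 33; 5.00: 27, 25; 8.00: 27, 16; 10.0: 25, 12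

(scatter of a reading: 2 percentage points)

- in the second phase: D; everything else is in the first
- charges count per volume of the first phase; a concentration in a rate is the amount of a species over the volume of its own phase; every rate counts per litre of the first phase
- the numbers in the tables scatter by 2 percentage points (one standard deviation)
- the earlier runs hold the two phases in the same ratio of volumes as the flask asked about

- ochre: doubling the amount of D, all else as stated
- violet: doubling the transfer coefficient of D, all else as stated

* amount of E at 15 min, in percent of the J charged
* the change that raises the amount of E at 15 min, in percent of the J charged most ("none" if none brings more than 2 percentage points) (ochre / violet / none)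
* amount of E at 15 min, in percent of the J charged, after violet

- So set E aside first and count the fraction of J left.
- Treat J as the limiting reagent, with D charged close to it. Expect a second-order loss, so the reciprocal of the fraction left grows with charge times time.
- Read the constant from alder at 8.00 min: 0.547 L mol⁻¹ s⁻¹. This is the clock constant: the reciprocal of the fraction left, less one, over charge times time.
- Test it on cedar at 10.0 min. It gives 37.9% J, and the reading is 36%, with a scatter of 2 percentage points.
- Watch alder slowly. At 0.500 min, J has lost 17.0% and E reads 11%, so formation leads.
- At 4.00 min, E reads 27% and J 33%. At 8.00 min, E still reads 27%.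
- At 10.0 min, E reads 25% and J 12%.
- Place the flask on this clock. Its charge is half of alder's, so 15 min matches alder at 7.50 min. My reckoning leaves 16.9% J and gives no figure for E.
- The forecast gives 23% E, none as the best change, and 23% after violet: “Violet only speeds the early stage, and E is already on its plateau.”
- The flask gives 18.2% E, none as the best change, and 18.1% after violet. Ochre moves E by 0.015 points and violet by −0.17 points.

    G ⇌ D, rate k1*([G] - [D]/K1) per volume of the first phase (partition coefficient = 2.70, kL = 0.0720 s⁻¹)
    J + G → E (k = 3.70 L mol⁻¹ s⁻¹)
    E → Q (k = 0.00260 s⁻¹)
    E ⇌ X (K = 1.20, k = 0.0600 s⁻¹)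

- The forecast stands within its tolerance. At 15.0 min, the flask holds 13.6% J against the clock's 16.9%. E is falling there, made at 0.715 of the net rate of its loss. Now read the same flask at 6.0 min. The clock gives 33.7% J, and that flask holds 33%. Its E stands at 23.2%, more than the 18.2% of the later reading.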